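**Strategy.** Ring B is disconnected across C1'–C2' and C5'–C6'. Its adjacent C1' carboxyl and C6' pentyl are the two carbons of an oct-2-ynoate triple bond. The C2'(OMe)–C3'–C4'(O-depside)–C5' fragment is a 1-methoxy-3-acyloxybutadiene whose acyl group is the finished ring A. One operation, a [4+2] cycloaddition followed in the same flask by quinone dehydrogenation, should close ring B and give the fully substituted, benzyl-protected depside. The precursor is the E-configured 4-methoxybuta-1,3-dien-2-yl ester of O-benzylated, 4-O-methylated olivetolic acid. It is made by ruthenium-catalysed addition of that acid to methoxybutenyne, so the hindered depside C–O bond exists before ring B does.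

Key step: step 7

Remark: the target has no stereocentre and no stereogenic double bond, so it is achiral and there is no enantiomer to select. The only stereochemical element in the route is the E/Z geometry of the dienyl ester.

**Step 1**
Reactants: 1 olivetolic acid (2,4-dihydroxy-6-pentylbenzoic acid)
Product: 2 methyl 2-hydroxy-4-methoxy-6-pentylbenzoate
Conditions: MeI (2.1 equiv), K2CO3 (2.2 equiv), acetone, rt → 40 °C
Reagents that add atoms: iodomethane, CI
Why: Carboxylate O-alkylation and Williamson etherification in one pot should methylate the carboxylate and the free 4-OH, while the 2-OH, hydrogen-bonded to the new ester carbonyl, is much less nucleophilic under carbonate conditions and stays free.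

**Step 2**
Reactants: 2 methyl 2-hydroxy-4-methoxy-6-pentylbenzoate
Product: 3 methyl 2-(benzyloxy)-4-methoxy-6-pentylbenzoate
Conditions: BnBr (1.3 equiv), K2CO3, KI (cat.), DMF, 60 °C
Reagents that add atoms: benzyl bromide, BrCc1ccccc1
Why: Williamson etherification of the chelated phenol, forced by the dipolar aprotic solvent, heat and iodide catalysis, should install the benzyl ether that is removed in the last step together with the benzyl ester.

**Step 3**
Reactants: 3 methyl 2-(benzyloxy)-4-methoxy-6-pentylbenzoate
Product: 4 2-(benzyloxy)-4-methoxy-6-pentylbenzoic acid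
Conditions: KOH (5 equiv), DMSO–H2O (4:1), 90 °C; then 1 M HCl, 0 °C
Reagents that add atoms: potassium hydroxide, [K+].[OH-]
Why: Saponification of the 2,6-disubstituted methyl ester needs poorly solvated hydroxide in hot aqueous DMSO, conditions to which the aryl methyl and aryl benzyl ethers are inert; cold acidification avoids protodecarboxylation.

**Step 4**
Reactants: 4 2-(benzyloxy)-4-methoxy-6-pentylbenzoic acid; 5 (Z)-1-methoxybut-1-en-3-yne (1.5 equiv, freed from methanol and water and distilled before use)
Product: 6 (Z)-4-methoxybuta-1,3-dien-2-yl 2-(benzyloxy)-4-methoxy-6-pentylbenzoate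
Conditions: [RuCl2(p-cymene)(PPh3)] (2 mol%), Na2CO3 (5 mol%), PhMe, 60 °C
Reagents that add atoms: none
Why: Ruthenium-catalysed Markovnikov addition of a carboxylic acid to the terminal alkyne of a conjugated enyne should place the carboxylate oxygen on the internal alkyne carbon, giving the 2-acyloxy-1,3-diene with the Z enol ether untouched and forming the depside C–O bond without any attack at the hindered acyl carbon.

**Step 5**
Reactants: 6 (Z)-4-methoxybuta-1,3-dien-2-yl 2-(benzyloxy)-4-methoxy-6-pentylbenzoate
Product: 7 (E)-4-methoxybuta-1,3-dien-2-yl 2-(benzyloxy)-4-methoxy-6-pentylbenzoate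
Conditions: PhSSPh (5 mol%), 400 nm LED, degassed C6H6, rt
Reagents that add atoms: none
Why: Thiyl-radical-catalysed Z/E equilibration of a conjugated diene (reversible addition of PhS• to the CH2 terminus, rotation in the allyl radical, β-scission) should favour the E isomer, because the Z-methoxy group clashes with the C2 acyloxy group in the s-trans conformer and with the C1 methylene in the s-cis conformer.

**Step 6**
Reactants: 8 oct-2-ynoic acid
Product: 9 benzyl oct-2-ynoate
Conditions: BnBr (1.05 equiv), K2CO3, DMF, rt
Reagents that add atoms: benzyl bromide, BrCc1ccccc1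
Why: SN2 alkylation of the carboxylate should give the benzyl ester cleanly at room temperature, with the conjugated alkyne left untouched by the weak base.

**Step 7**
Reactants: 7 (E)-4-methoxybuta-1,3-dien-2-yl 2-(benzyloxy)-4-methoxy-6-pentylbenzoate; 9 benzyl oct-2-ynoate (3 equiv)
Product: 11 benzyl 4-{[2-(benzyloxy)-4-methoxy-6-pentylbenzoyl]oxy}-2-methoxy-6-pentylbenzoate, via cyclohexa-1,4-diene cycloadduct 10 (not isolated)
Conditions: PhMe (2 M), 2,6-di-tert-butyl-4-methylpyridine (0.1 equiv), BHT (cat.), 120 °C, sealed tube; then 0 °C, NaHCO3 (s), DDQ (1.1 equiv), 0 °C → rt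
Reagents that add atoms: none
Why: The donor-substituted diene 7 (HOMO raised by the C4 methoxy and C2 acyloxy groups, largest coefficient at the CH2 terminus) and the ynoate 9 (LUMO largest at the pentyl-bearing β-carbon) should combine in a concerted, asynchronous normal-demand [4+2] cycloaddition that forms C5'–C6' slightly ahead of C1'–C2' and gives the 1,4-cyclohexadiene 10. The closest known reaction type is the Diels–Alder reaction of Danishefsky-type 1-alkoxy-3-oxy-dienes and of 2-acyloxy-1,3-dienes with acetylenic esters, followed by quinone dehydrogenation of the cyclohexa-1,4-diene. Ring B, the only ring formed, is closed intermolecularly by this cycloaddition, both new σ-bonds arising in the same step from the s-cis conformer of the E-diene. The single new stereocentre, the methoxy-bearing C2' of 10, arises as a racemate and is erased on aromatisation, so no stereocontrol is required. Two selectivities are needed: head-to-tail regiochemistry, secured by the matched polarisation of diene and ynoate, and hydride abstraction by DDQ from the doubly allylic, oxygen-activated C2'–H (followed by loss of the C5' proton) outrunning ionisation of the allylic methyl ether, secured by a strictly acid-free thermal stage (hindered pyridine, non-polar solvent) and by adding DDQ cold over solid NaHCO3. DDQ is introduced only after 7 has been consumed, because the quinone would otherwise attack the electron-rich diene itself.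

**Step 8**
Reactants: 11 benzyl 4-{[2-(benzyloxy)-4-methoxy-6-pentylbenzoyl]oxy}-2-methoxy-6-pentylbenzoate
Product: 12 2'-O-methylperlatolic acid (4-[(2-hydroxy-4-methoxy-6-pentylbenzoyl)oxy]-2-methoxy-6-pentylbenzoic acid)
Conditions: H2 (1 atm), 10% Pd/C, EtOAc, rt
Reagents that add atoms: none
Why: Catalytic hydrogenolysis should cleave the benzyl ether and the benzyl ester together under neutral conditions that leave the base-sensitive aryl ester of the depside, the methyl ethers and the arenes intact.

**Compound list**
1 | olivetolic acid (2,4-dihydroxy-6-pentylbenzoic acid) | CCCCCc1cc(O)cc(O)c1C(=O)O | starting material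
2 | methyl 2-hydroxy-4-methoxy-6-pentylbenzoate | CCCCCc1cc(OC)cc(O)c1C(=O)OC | intermediate
3 | methyl 2-(benzyloxy)-4-methoxy-6-pentylbenzoate | CCCCCc1cc(OC)cc(OCc2ccccc2)c1C(=O)OC | intermediate
4 | 2-(benzyloxy)-4-methoxy-6-pentylbenzoic acid | CCCCCc1cc(OC)cc(OCc2ccccc2)c1C(=O)O | intermediate
5 | (Z)-1-methoxybut-1-en-3-yne | CO/C=C\C#C | starting material
6 | (Z)-4-methoxybuta-1,3-dien-2-yl 2-(benzyloxy)-4-methoxy-6-pentylbenzoate | CCCCCc1cc(OC)cc(OCc2ccccc2)c1C(=O)OC(=C)/C=C\OC | intermediate
7 | (E)-4-methoxybuta-1,3-dien-2-yl 2-(benzyloxy)-4-methoxy-6-pentylbenzoate | CCCCCc1cc(OC)cc(OCc2ccccc2)c1C(=O)OC(=C)/C=C/OC | intermediate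
8 | oct-2-ynoic acid | CCCCCC#CC(=O)O | starting material
9 | benzyl oct-2-ynoate | CCCCCC#CC(=O)OCc1ccccc1 | intermediate
10 | benzyl 4-{[2-(benzyloxy)-4-methoxy-6-pentylbenzoyl]oxy}-6-methoxy-2-pentylcyclohexa-1,4-diene-1-carboxylate (racemic at the methoxy-bearing carbon; not isolated) | CCCCCC1=C(C(=O)OCc2ccccc2)C(OC)C=C(OC(=O)c2c(CCCCC)cc(OC)cc2OCc2ccccc2)C1 | intermediate
11 | benzyl 4-{[2-(benzyloxy)-4-methoxy-6-pentylbenzoyl]oxy}-2-methoxy-6-pentylbenzoate | CCCCCc1cc(OC)cc(OCc2ccccc2)c1C(=O)Oc1cc(CCCCC)c(C(=O)OCc2ccccc2)c(OC)c1 | intermediate
12 | 2'-O-methylperlatolic acid | CCCCCc1cc(OC)cc(O)c1C(=O)Oc1cc(CCCCC)c(C(=O)O)c(OC)c1 | target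

**Step count.** Total: 8 steps. Longest linear sequence: 7 steps (steps 1, 2, 3, 4, 5, 7, 8); step 6 is a one-step side branch.

**Steps most likely to fail**

Step 7. The cycloadduct may lose methanol by acid- or heat-induced 1,4-elimination before it can be dehydrogenated, which would give the arene without the 2'-methoxy group. Alternatively, the cycloaddition with the β-alkyl ynoate may be so slow that the diene polymerises. The fallback abandons the cycloaddition and forms the depside bond by classical acylation; it sets out from 1 and 4 and returns at 11. Double benzylation of 1 (BnBr 2.1 equiv, K2CO3, acetone) would give benzyl 4-(benzyloxy)-2-hydroxy-6-pentylbenzoate F1, again leaving the chelated 2-OH free. Methylation (MeI, K2CO3, DMF, 60 °C) would give benzyl 4-(benzyloxy)-2-methoxy-6-pentylbenzoate F2. Hydrogenolysis (H2, Pd/C, EtOAc) would give 4-hydroxy-2-methoxy-6-pentylbenzoic acid F3. Selective carboxylate alkylation (BnBr 1.0 equiv, KHCO3, DMF, rt) would give benzyl 4-hydroxy-2-methoxy-6-pentylbenzoate F4. Condensation of F4 with acid 4 by the mixed trifluoroacetic anhydride method (TFAA, PhMe, rt) should then give 11, which continues through step 8.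

Step 4. The carboxylic acid may protonate the enol ether of the enyne, leading to acetal formation or hydrolysis. The addition may also give some anti-Markovnikov product, or the enyne may oligomerise on the metal. The fallback transfers the acyl group to a preformed E-dienolate oxygen; it sets out from 4 and returns at 7, so step 5 is no longer needed. Acid 4 would be converted into 2-(benzyloxy)-4-methoxy-6-pentylbenzoyl fluoride F5 (cyanuric fluoride, pyridine, CH2Cl2, 0 °C). F5 would then be combined with commercial (E)-1-methoxy-3-(trimethylsilyloxy)buta-1,3-diene (CO/C=C/C(=C)O[Si](C)(C)C) and catalytic anhydrous fluoride (TBAT, THF, −78 → 0 °C). O-Acylation of the liberated dienolate by the hindered acyl fluoride should give 7 directly with the E geometry already in place.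

Step 5. Equilibration may stop short of useful E content, or the diene may be consumed by irreversible radical addition, polymerisation or trace-acid hydrolysis during irradiation. The fallback takes the E geometry from a stereodefined enyne and avoids isomerisation; it sets out from 4 and returns at 7. Commercial (E)-4-methoxybut-3-en-2-one (CO/C=C/C(C)=O) would be deprotonated at the methyl group and phosphorylated (LDA, THF, −78 °C; ClP(O)(OEt)2) to give diethyl (E)-4-methoxybuta-1,3-dien-2-yl phosphate F6. Elimination (LDA 2.2 equiv, THF, −78 °C → rt, then water) would give (E)-1-methoxybut-1-en-3-yne F7. Ruthenium-catalysed addition of 4 to F7 under the conditions of step 4 should then give 7.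

**Further compounds**
F1 | step 7 | benzyl 4-(benzyloxy)-2-hydroxy-6-pentylbenzoate | CCCCCc1cc(OCc2ccccc2)cc(O)c1C(=O)OCc1ccccc1
F2 | step 7 | benzyl 4-(benzyloxy)-2-methoxy-6-pentylbenzoate | CCCCCc1cc(OCc2ccccc2)cc(OC)c1C(=O)OCc1ccccc1
F3 | step 7 | 4-hydroxy-2-methoxy-6-pentylbenzoic acid | CCCCCc1cc(O)cc(OC)c1C(=O)O
F4 | step 7 | benzyl 4-hydroxy-2-methoxy-6-pentylbenzoate | CCCCCc1cc(O)cc(OC)c1C(=O)OCc1ccccc1
F5 | step 4 | 2-(benzyloxy)-4-methoxy-6-pentylbenzoyl fluoride | CCCCCc1cc(OC)cc(OCc2ccccc2)c1C(=O)F
F6 | step 5 | diethyl (E)-4-methoxybuta-1,3-dien-2-yl phosphate | CCOP(=O)(OCC)OC(=C)/C=C/OC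
F7 | step 5 | (E)-1-methoxybut-1-en-3-yne | CO/C=C/C#C
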